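**Retrosynthetic overview**
- The target comes from one hydrogenolysis that removes two benzyl ethers and one diphenylmethylene ketal from a fully protected flavone 3'-sulfate salt; the sulfate is untouched.
- The protected flavone sulfate comes from an o-hydroxyaryl 1,3-diketone. The pyranone ring is closed by O1–C2 bond formation (dehydrative oxa-cyclisation) in the same pot that sulfates the only free ring-B phenol.
- The diketone comes from a Claisen condensation of the ring-A methyl ketone with the ring-B methyl ester.
- Ring B is methyl gallate with two adjacent OH groups tied as a diphenylmethylene ketal, so exactly one OH (the future sulfate site) stays free. Ring A is 2',4',6'-trihydroxyacetophenone, di-O-benzylated.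
- Rings A and B are bought; the pyranone ring is the only ring formed, and it is formed last.

Assumption: the target has no stereocentre and no stereogenic double bond, so it is a single achiral compound and no stereocontrol is needed; it is delivered as the free hydrogen sulfate as drawn.

**Step 1**
Reactants: 1 2',4',6'-trihydroxyacetophenone; 2 benzyl bromide
Product: 3 1-[2,4-bis(benzyloxy)-6-hydroxyphenyl]ethan-1-one
Conditions: BnBr (2.1 equiv), K2CO3 (2.2 equiv), DMF, 0 to 25 °C
Reagents that add atoms: benzyl bromide, BrCc1ccccc1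
Why: Williamson ether synthesis in which the para OH and one ortho OH are alkylated while the remaining ortho OH, held in a strong hydrogen bond to the ketone, stays free; no stereocentre is involved.

**Step 2**
Reactants: 4 methyl gallate; 5 dichlorodiphenylmethane
Product: 6 methyl 7-hydroxy-2,2-diphenyl-1,3-benzodioxole-5-carboxylate
Conditions: Ph2CCl2 (1.3 equiv), neat, 180 °C, 20 min
Reagents that add atoms: dichlorodiphenylmethane, ClC(Cl)(c1ccccc1)c1ccccc1
Why: Ketal formation from a geminal dichloride and a catechol pair; only adjacent OH groups can close the five-membered ring and, by the symmetry of methyl gallate, either adjacent pair gives the same product with exactly one free OH.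

**Step 3**
Reactants: 3 1-[2,4-bis(benzyloxy)-6-hydroxyphenyl]ethan-1-one; 6 methyl 7-hydroxy-2,2-diphenyl-1,3-benzodioxole-5-carboxylate
Product: 7 1-[2,4-bis(benzyloxy)-6-hydroxyphenyl]-3-(7-hydroxy-2,2-diphenyl-1,3-benzodioxol-5-yl)propane-1,3-dione
Conditions: LiN(SiMe3)2 (4.5 equiv), THF, −78 °C to reflux; then cold dilute aq. HCl
Reagents that add atoms: none
Why: Crossed Claisen condensation of the phenoxide/enolate dianion of 3 with the ester of 6, driven by irreversible deprotonation of the 1,3-diketone; any O-acylated material rearranges to the same diketone under the base (Baker–Venkataraman), and no stereocentre is formed.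

**Step 4**
Reactants: 7 1-[2,4-bis(benzyloxy)-6-hydroxyphenyl]-3-(7-hydroxy-2,2-diphenyl-1,3-benzodioxol-5-yl)propane-1,3-dione; 8 sulfur trioxide–triethylamine complex
Product: 11 triethylammonium 6-[5,7-bis(benzyloxy)-4-oxo-4H-chromen-2-yl]-2,2-diphenyl-1,3-benzodioxol-4-yl sulfate, via ring-B aryl sulfate of the diketone 9 (not isolated), via 2-sulfooxyflavanone disulfate salt 10 (not isolated)
Conditions: SO3·NEt3 (3 equiv), pyridine, 25 °C (2 h) then 70 °C (8 h); MeOH quench; SiO2 (CH2Cl2/MeOH/Et3N)
Reagents that add atoms: sulfur trioxide–triethylamine complex, CC[N+](CC)(CC)S(=O)(=O)[O-]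
Why: Proposed new method: a sulfative cyclodehydration in which SO3·NEt3 first O-sulfates the only unchelated phenol (ring B, giving 9) and then the enol oxygen at the future C2, the chelated ring-A phenol adds 6-endo to that carbon to make the O1–C2 bond (hemiketal sulfate 10, racemic and transient), and hydrogen sulfate is expelled with loss of H3 to give the aromatic 4-pyranone, so one reagent acts as sulfating agent and as water acceptor under non-acidic conditions that spare the benzyl ethers, the ketal and the new aryl sulfate; the closest known reaction types are the acid-catalysed cyclodehydration of o-hydroxyaryl 1,3-diketones (Baker–Venkataraman flavone synthesis) and alcohol dehydration through sulfate or sulfamate esters (Burgess-type).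

**Step 5**
Reactants: 11 triethylammonium 6-[5,7-bis(benzyloxy)-4-oxo-4H-chromen-2-yl]-2,2-diphenyl-1,3-benzodioxol-4-yl sulfate
Product: 13 tricetin 3'-sulfate (2,3-dihydroxy-5-(5,7-dihydroxy-4-oxo-4H-chromen-2-yl)phenyl hydrogen sulfate), via triethylammonium salt of the target 12 (not isolated)
Conditions: H2 (1 atm), Pd(OH)2/C, THF/MeOH 1:1, 25 °C; then Dowex 50W (H+ form), H2O/MeOH, 0 °C; freeze-dry at once
Reagents that add atoms: none
Why: Hydrogenolysis of the benzylic C–O bonds of both benzyl ethers and the diphenylmethylene ketal over palladium, to which aryl sulfate monoesters and the flavone C2=C3 bond are inert at 1 atm, followed by cold cation exchange to the free acid; no stereocentre exists in the product.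

**Compound list**
1 | 2',4',6'-trihydroxyacetophenone | CC(=O)c1c(O)cc(O)cc1O | starting material
2 | benzyl bromide | BrCc1ccccc1 | starting material
3 | 1-[2,4-bis(benzyloxy)-6-hydroxyphenyl]ethan-1-one | CC(=O)c1c(O)cc(OCc2ccccc2)cc1OCc1ccccc1 | intermediate
4 | methyl gallate (methyl 3,4,5-trihydroxybenzoate) | COC(=O)c1cc(O)c(O)c(O)c1 | starting material
5 | dichlorodiphenylmethane | ClC(Cl)(c1ccccc1)c1ccccc1 | starting material
6 | methyl 7-hydroxy-2,2-diphenyl-1,3-benzodioxole-5-carboxylate | COC(=O)c1cc(O)c2OC(c3ccccc3)(c3ccccc3)Oc2c1 | intermediate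
7 | 1-[2,4-bis(benzyloxy)-6-hydroxyphenyl]-3-(7-hydroxy-2,2-diphenyl-1,3-benzodioxol-5-yl)propane-1,3-dione (achiral; drawn as the diketo tautomer) | O=C(CC(=O)c1cc(O)c2OC(c3ccccc3)(c3ccccc3)Oc2c1)c1c(O)cc(OCc2ccccc2)cc1OCc1ccccc1 | intermediate
8 | sulfur trioxide–triethylamine complex | CC[N+](CC)(CC)S(=O)(=O)[O-] | starting material
9 | triethylammonium 6-{3-[2,4-bis(benzyloxy)-6-hydroxyphenyl]-3-oxopropanoyl}-2,2-diphenyl-1,3-benzodioxol-4-yl sulfate (formed in the flask, not isolated) | CC[NH+](CC)CC.[O-]S(=O)(=O)Oc1cc(C(=O)CC(=O)c2c(O)cc(OCc3ccccc3)cc2OCc2ccccc2)cc2OC(c3ccccc3)(c3ccccc3)Oc12 | intermediate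
10 | bis(triethylammonium) salt of 5,7-bis(benzyloxy)-2-[2,2-diphenyl-7-(sulfonatooxy)-1,3-benzodioxol-5-yl]-4-oxochroman-2-yl sulfate (racemic at C2, transient, not isolated) | CC[NH+](CC)CC.CC[NH+](CC)CC.[O-]S(=O)(=O)OC1(CC(=O)c2c(OCc3ccccc3)cc(OCc3ccccc3)cc2O1)c1cc(OS(=O)(=O)[O-])c2OC(c3ccccc3)(c3ccccc3)Oc2c1 | intermediate
11 | triethylammonium 6-[5,7-bis(benzyloxy)-4-oxo-4H-chromen-2-yl]-2,2-diphenyl-1,3-benzodioxol-4-yl sulfate (achiral) | CC[NH+](CC)CC.[O-]S(=O)(=O)Oc1cc(-c2cc(=O)c3c(OCc4ccccc4)cc(OCc4ccccc4)cc3o2)cc2OC(c3ccccc3)(c3ccccc3)Oc12 | intermediate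
12 | triethylammonium 2,3-dihydroxy-5-(5,7-dihydroxy-4-oxo-4H-chromen-2-yl)phenyl sulfate (formed in the flask, not isolated) | CC[NH+](CC)CC.O=c1cc(-c2cc(O)c(O)c(OS(=O)(=O)[O-])c2)oc2cc(O)cc(O)c12 | intermediate
13 | tricetin 3'-sulfate, 2,3-dihydroxy-5-(5,7-dihydroxy-4-oxo-4H-chromen-2-yl)phenyl hydrogen sulfate (achiral) | O=c1cc(-c2cc(O)c(O)c(OS(=O)(=O)O)c2)oc2cc(O)cc(O)c12 | target

**Step count and risks**

Total steps: 5. Longest linear sequence: 4 steps (1 → 3 → 7 → 11 → 13, or equally 4 → 6 → 7 → 11 → 13).

The three steps most likely to fail are steps 4, 3 and 1. The final hydrogenolysis is the standard way to unmask benzyl- and diphenylmethylene-protected flavonoid sulfates and ranks below them; the free acid should be kept cold and dry, or neutralised to its potassium salt for storage.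

Step 4, the proposed sulfative ring closure, is the least certain. The chelated ring-A phenol could be sulfated before it cyclises, or the C2-sulfate could simply hydrolyse back to 7 on work-up. The fallback uses known chemistry and sets out from 7. Acid-catalysed cyclodehydration (p-toluenesulfonic acid, 10 mol %, toluene, 90 °C) gives 5,7-bis(benzyloxy)-2-(7-hydroxy-2,2-diphenyl-1,3-benzodioxol-5-yl)-4H-chromen-4-one F1. Its single free phenol is then sulfated in the ordinary way (SO3·NEt3, pyridine, 40 °C), and the sequence comes back to the route at 11. Any F1 already present in crude 7 is converted to 11 under the step 4 conditions as well.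

Step 3 may be sluggish because the ester of 6 reacts as an electron-rich lithium phenoxide. The fallback sets out from 6 and moves the sulfation ahead of the carbon–carbon union. SO3·NEt3 in pyridine at 40 °C gives triethylammonium 6-(methoxycarbonyl)-2,2-diphenyl-1,3-benzodioxol-4-yl sulfate F2, whose anionic sulfate is inert to amide base and no longer deactivates the ester. Claisen condensation of F2 with 3 (LiN(SiMe3)2, 4 equiv, THF, −78 to 50 °C; triethylammonium acetate buffer work-up) comes back to the route at 9, now isolated. Compound 9 then needs only the dehydrative half of step 4 (1.5 equiv of 8). This Claisen on a sulfate-bearing ester is itself unprecedented, so it is a reasoned alternative, not a proven one.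

Step 1 can give C-benzylated and over- or under-alkylated material. The fallback sets out from 1. Exhaustive O-benzylation (BnBr 3.5 equiv, K2CO3, DMF, 80 °C) gives 1-[2,4,6-tris(benzyloxy)phenyl]ethan-1-one F3. Chelation-controlled removal of one benzyl group ortho to the carbonyl (MgBr2·OEt2, toluene/Et2O, reflux) then comes back to the route at 3.

**Further compounds**
F1 | step 4 | 5,7-bis(benzyloxy)-2-(7-hydroxy-2,2-diphenyl-1,3-benzodioxol-5-yl)-4H-chromen-4-one | O=c1cc(-c2cc(O)c3OC(c4ccccc4)(c4ccccc4)Oc3c2)oc2cc(OCc3ccccc3)cc(OCc3ccccc3)c12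
F2 | step 3 | triethylammonium 6-(methoxycarbonyl)-2,2-diphenyl-1,3-benzodioxol-4-yl sulfate | CC[NH+](CC)CC.COC(=O)c1cc(OS(=O)(=O)[O-])c2OC(c3ccccc3)(c3ccccc3)Oc2c1
F3 | step 1 | 1-[2,4,6-tris(benzyloxy)phenyl]ethan-1-one | CC(=O)c1c(OCc2ccccc2)cc(OCc2ccccc2)cc1OCc1ccccc1
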